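Readings and results come from a simulation with constants of no real substance; scatter was added.

Start from the amounts: the larch run charged more substrate than the flask, at the same equivalents of partner.

| flask | substrate | partner | remark | time |
|---|---|---|---|---|
| larch | 0.075 M | 1.5 equiv | run made earlier |  |
| flask | 0.050 M | 1.50 equiv |  | 80 min |

- larch (time / min: substrate / %, bis adduct / %): 0.417: 89, 0; 1.33: 69, 3; 2.50: 55, 7; 3.00: 55, 4; 5.00: 48, 7; 6.00: 45, 4; 8.00: 42, 8

(each reading ± 2 percentage points)

- the reaction counts as stopped when no species that holds the substrate changes by six tenths of a point or more over the second half of the time
- what has gone from substrate into another species counts as reacted, even if it can come back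

- the state of affairs at 80 min: stopped, and by what, or still going (all of the substrate has reacted / it is still moving / the partner has run out first)
- share of the substrate used up at 80 min
- bis adduct at 80 min, in percent of the substrate charged

Apply the bench rule first: with partner in excess, treat the larch run as pseudo-first-order and take the slope of ln c(substrate) from its first reading, 0.279 min⁻¹. Held to 8.00 min, that slope leaves 10.7% of the substrate, but the reading is 42%. Take the ratio of the logarithmic falls, 0.389, as the border of the rule. Then replace the falling curve of c(partner) by its mean: full charge for a lifetime 3.10 min, then none. Suppose this lifetime does not depend on the charge. At fixed equivalents c(partner) goes with the substrate charge, so under this supposition the fall does too. Take the last larch reading as the stall and carry the stall dose, the logarithmic fall of substrate at the stall per molar of substrate charged at these equivalents, 11.6 M⁻¹.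

For the flask, 80 min is 25.8 lifetimes, so commit to a stop by loss of partner. The dose gives conversion 43.9%. Scaling the mean of the last four bis adduct readings by the charges gives 3.83%.

The forecast says it is still moving, with conversion 55% and bis adduct 15%, a higher conversion than mine; it reads the levelling thus: “That points to a reversible first addition”.

The flask ends thus: the partner has run out first, with conversion 44.1% and bis adduct 4.17%.

    partner → decomposed reagent (k = 0.00643 s⁻¹)
    partner + first product → bis adduct + by-product (k = 0.0446 M⁻¹ s⁻¹)
    substrate + by-product ⇌ idle adduct, settled at all times (K = 1600 M⁻¹)
    substrate + partner → first product + by-product (k = 0.0271 M⁻¹ s⁻¹)

In the flask at 1.51 min, the half-life of partner by decomposition is 1.8 min, shorter than the 11 min by its reaction with substrate. Partner, the limiting reagent here, stands at 0% of its charge at 80.0 min, less than the 56% of substrate left. The dose gave this flask a logarithmic fall of substrate of 0.578, and the flask shows 0.580. For the neighbour charged with 0.20 M at the same equivalents, the dose gives 9.83% of the substrate left, and that flask holds 11% at 80.0 min.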